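**Retrosynthetic overview**

- In ring B the single phenolic oxygen O4' is flanked at C3' and C5' by two five-carbon units: the open prenyl group and the C(CH3)2–CH=CH bridge of the pyran ring. These are the same group at two oxidation levels, so the pyran ring is opened to a 3',5'-diprenyl-4'-phenol whose two prenyl groups are exchanged by rotation about the C2–C1' bond.
- The pyran ring is closed in the last step by dehydrogenation to an ortho-quinone methide and oxa-6π electrocyclisation. Either prenyl group gives the same product, and the one oxygen allows only one closure.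
- The two prenyl groups come from a twofold Stille coupling on a 3',5'-dibromoflavanone. Its C2–C1' bond and the C2 stereocentre come from a catalytic asymmetric conjugate addition of an arylboronic acid to a chromone.
- The boronic acid is made by sterically controlled C–H borylation of protected 2,6-dibromophenol.
- Ring order: ring A and the pyranone ring C arrive with 7-hydroxychromone, ring B arrives with 2,6-dibromophenol, and the pyran ring is closed last.

Key step: step 7

Assumption: (S)-4-tert-butyl-2-(pyridin-2-yl)-4,5-dihydrooxazole is taken to deliver the aryl group to the chromone face that gives the (2R)-flavanone, by analogy with the face it selects on 3-substituted cyclohexenones; if the opposite sense is found, the (R)-ligand takes its place.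

**Route**

Step 1
Reactants: 1 7-hydroxy-4H-chromen-4-one
Product: 2 7-(methoxymethoxy)-4H-chromen-4-one
Conditions: MOMCl, K2CO3, acetone, 0 °C to rt
Reagents that add atoms: chloromethyl methyl ether, COCCl
Why: Williamson-type O-alkylation of the acidic 7-OH gives the methoxymethyl ether, so that no phenoxide lowers the acceptor strength of the chromone in the later conjugate addition.

Step 2
Reactants: 3 2,6-dibromophenol
Product: 4 1,3-dibromo-2-(methoxymethoxy)benzene
Conditions: NaH, THF, 0 °C; then MOMCl, 0 °C to rt
Reagents that add atoms: chloromethyl methyl ether, COCCl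
Why: O-alkylation of the sodium phenoxide (methoxymethyl protection) masks the oxygen through the borylation and the two metal-catalysed couplings.

Step 3
Reactants: 4 1,3-dibromo-2-(methoxymethoxy)benzene
Product: 6 [3,5-dibromo-4-(methoxymethoxy)phenyl]boronic acid, via aryl pinacol boronate 5 (not isolated)
Conditions: [Ir(OMe)(cod)]2 (1.5 mol %), 4,4'-di-tert-butyl-2,2'-bipyridine (3 mol %), B2pin2 (0.6 equiv), THF, 80 °C; then NaIO4, NH4OAc, acetone/H2O, rt
Reagents that add atoms: bis(pinacolato)diboron, CC1(C)OB(OC1(C)C)B1OC(C)(C)C(C)(C)O1; water, O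
Why: Iridium-catalysed aromatic C–H borylation is sterically controlled and should take the only C–H with no ortho substituent (para to the oxygen) while sparing the C–Br bonds, and periodate cleavage of the pinacol ester then frees the boronic acid.

Step 4
Reactants: 2 7-(methoxymethoxy)-4H-chromen-4-one; 6 [3,5-dibromo-4-(methoxymethoxy)phenyl]boronic acid
Product: 7 (2R)-2-[3,5-dibromo-4-(methoxymethoxy)phenyl]-7-(methoxymethoxy)-2,3-dihydro-4H-chromen-4-one
Conditions: Pd(OCOCF3)2 (5 mol %), (S)-4-tert-butyl-2-(pyridin-2-yl)-4,5-dihydrooxazole (6 mol %), NH4PF6 (30 mol %), H2O (5 equiv), ClCH2CH2Cl, 60 °C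
Reagents that add atoms: none
Why: Palladium-catalysed asymmetric conjugate addition of an arylboronic acid to a chromone (transmetalation, face-selective insertion of C2=C3 into the aryl–palladium bond, protonolysis of the palladium enolate) sets C2 under control of the chiral pyridine-oxazoline ligand; the cycle stays at divalent palladium, so the C–Br bonds should survive, and the non-basic medium should prevent retro-oxa-Michael racemisation.

Step 5
Reactants: 7 (2R)-2-[3,5-dibromo-4-(methoxymethoxy)phenyl]-7-(methoxymethoxy)-2,3-dihydro-4H-chromen-4-one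
Product: 8 (2R)-7-(methoxymethoxy)-2-[4-(methoxymethoxy)-3,5-bis(3-methylbut-2-en-1-yl)phenyl]-2,3-dihydro-4H-chromen-4-one
Conditions: tributyl(3-methylbut-2-en-1-yl)stannane (2.6 equiv), Pd(PPh3)4 (10 mol %), toluene, 100 °C
Reagents that add atoms: tributyl(3-methylbut-2-en-1-yl)stannane, CCCC[Sn](CCCC)(CCCC)CC=C(C)C
Why: A twofold Stille coupling on the two equivalent aryl bromides should deliver both prenyl groups in their linear form, since the allylpalladium intermediate reductively eliminates at its less hindered terminus, and the base-free conditions should leave C2 untouched.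

Step 6
Reactants: 8 (2R)-7-(methoxymethoxy)-2-[4-(methoxymethoxy)-3,5-bis(3-methylbut-2-en-1-yl)phenyl]-2,3-dihydro-4H-chromen-4-one
Product: 9 (2R)-7-hydroxy-2-[4-hydroxy-3,5-bis(3-methylbut-2-en-1-yl)phenyl]-2,3-dihydro-4H-chromen-4-one
Conditions: 3 M HCl (aq), MeOH, 45 °C
Reagents that add atoms: none
Why: Acid-catalysed acetal cleavage (transacetalisation to methanol) frees both phenols at once; the flavanone centre is stable to dilute acid, and the mild temperature should keep the prenyl groups from Markovnikov cyclisation onto the freed 4'-OH.

Step 7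
Reactants: 9 (2R)-7-hydroxy-2-[4-hydroxy-3,5-bis(3-methylbut-2-en-1-yl)phenyl]-2,3-dihydro-4H-chromen-4-one
Product: 11 ent-abyssinone III, via ortho-quinone methide 10 (not isolated)
Conditions: DDQ (1.05 equiv), toluene, 0 °C to rt
Reagents that add atoms: none
Why: DDQ should abstract hydride from the benzylic and allylic CH2 of one prenyl group ortho to the free 4'-OH and, after loss of the phenolic proton, give the ortho-quinone methide 10, a 1-oxatriene that closes to the 2H-chromene and restores the aromaticity of ring B. The closest known reaction type is the DDQ dehydrogenative cyclisation of ortho-prenylphenols to 2,2-dimethyl-2H-chromenes. The pyran ring closes by a thermal disrotatory oxa-6π electrocyclisation that forms the O–C(CH3)2 bond; only the geometry of 10 with the dienyl chain turned towards the carbonyl oxygen can close, and the two geometries should interconvert, so both drain into 11. No stereocentre is formed, and C2 is not part of the reacting system and should keep its configuration under neutral aprotic conditions at room temperature. No choice between the prenyl groups is needed because rotation about the C2–C1' bond exchanges them and either closure gives the same compound, and a second closure is excluded because ring B has only one oxygen. Chemoselectivity over hydride loss from C2–H and over ring A rests on the prenyl CH2 being the best hydride donor (the cation is allylic and oxygen-stabilised), while C2–H lies beta to the C4 carbonyl and the 7-OH ring is deactivated by that carbonyl; the near-stoichiometric charge of DDQ guards the second prenyl group.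

**Compound list**

1 | 7-hydroxy-4H-chromen-4-one | O=c1ccoc2cc(O)ccc12 | starting material
2 | 7-(methoxymethoxy)-4H-chromen-4-one | COCOc1ccc2c(c1)occc2=O | intermediate
3 | 2,6-dibromophenol | Oc1c(Br)cccc1Br | starting material
4 | 1,3-dibromo-2-(methoxymethoxy)benzene | COCOc1c(Br)cccc1Br | intermediate
5 | 2-[3,5-dibromo-4-(methoxymethoxy)phenyl]-4,4,5,5-tetramethyl-1,3,2-dioxaborolane | COCOc1c(Br)cc(cc1Br)B1OC(C)(C)C(C)(C)O1 | intermediate (not isolated)
6 | [3,5-dibromo-4-(methoxymethoxy)phenyl]boronic acid | COCOc1c(Br)cc(cc1Br)B(O)O | intermediate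
7 | (2R)-2-[3,5-dibromo-4-(methoxymethoxy)phenyl]-7-(methoxymethoxy)-2,3-dihydro-4H-chromen-4-one | COCOc1c(Br)cc(cc1Br)[C@H]1CC(=O)c2ccc(OCOC)cc2O1 | intermediate
8 | (2R)-7-(methoxymethoxy)-2-[4-(methoxymethoxy)-3,5-bis(3-methylbut-2-en-1-yl)phenyl]-2,3-dihydro-4H-chromen-4-one | COCOc1c(CC=C(C)C)cc(cc1CC=C(C)C)[C@H]1CC(=O)c2ccc(OCOC)cc2O1 | intermediate
9 | (2R)-7-hydroxy-2-[4-hydroxy-3,5-bis(3-methylbut-2-en-1-yl)phenyl]-2,3-dihydro-4H-chromen-4-one | CC(C)=CCc1cc(cc(CC=C(C)C)c1O)[C@H]1CC(=O)c2ccc(O)cc2O1 | intermediate
10 | (2R)-7-hydroxy-2-[5-(3-methylbut-2-en-1-yl)-3-(3-methylbut-2-en-1-ylidene)-4-oxocyclohexa-1,5-dien-1-yl]-2,3-dihydro-4H-chromen-4-one (ortho-quinone methide, either geometry of the exocyclic alkene) | CC(C)=CCC1=CC(=CC(=CC=C(C)C)C1=O)[C@H]1CC(=O)c2ccc(O)cc2O1 | intermediate (not isolated)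
11 | ent-abyssinone III, (2R)-7-hydroxy-2-[2,2-dimethyl-8-(3-methylbut-2-en-1-yl)-2H-chromen-6-yl]-2,3-dihydro-4H-chromen-4-one | CC(C)=CCc1cc([C@H]2CC(=O)c3ccc(O)cc3O2)cc2c1OC(C)(C)C=C2 | target

**Step count**

Total steps: 7. Longest linear sequence: 6 steps (2,6-dibromophenol through steps 2, 3, 4, 5, 6 and 7).

**Steps most likely to fail, with fallbacks**

Risk at step 7: competing hydride abstraction at the para-hydroxybenzylic C2–H (leading to dehydrogenation towards the flavone level or to ring opening with loss of configuration) and over-oxidation at the second prenyl group. The fallback sets out from 9 and comes back at 11, replacing hydride abstraction by an electrophile-induced closure. N-(Phenylselanyl)phthalimide (1.05 equiv) with catalytic camphorsulfonic acid in CH2Cl2 at −78 °C should effect a 6-endo seleno-etherification of one prenyl group, the oxygen attacking the tertiary carbon, to give (2R)-7-hydroxy-2-[2,2-dimethyl-8-(3-methylbut-2-en-1-yl)-3-(phenylselanyl)-3,4-dihydro-2H-chromen-6-yl]-2,3-dihydro-4H-chromen-4-one F1 as both epimers at the selenium-bearing carbon, which is of no consequence. Oxidation with NaIO4 in THF/MeOH/H2O at 0 °C to rt should give the corresponding selenoxide F2, whose syn elimination can only take a benzylic C4 hydrogen and should give 11.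

Risk at step 4: slow addition to the electron-rich 7-alkoxychromone with competing protodeboronation, or insufficient facial selectivity. The fallback sets out from 2 and 6 and comes back at 7, replacing asymmetric induction by resolution. The same conjugate addition run with Pd(OCOCF3)2 and achiral 2,2'-bipyridine in aqueous ClCH2CH2Cl at 60 °C should give racemic 2-[3,5-dibromo-4-(methoxymethoxy)phenyl]-7-(methoxymethoxy)-2,3-dihydro-4H-chromen-4-one F3. Preparative chromatography on a chiral stationary phase (supercritical CO2/MeOH) should then separate 7 from the (2S)-enantiomer F4, which is set aside.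

Risk at step 5: allylic transposition during the prenyl transfer (coupling through the tertiary terminus) and an incomplete second coupling. The fallback sets out from 7 and comes back at 8, building each prenyl group in two stages. A twofold Stille coupling with allyltributylstannane (Pd(PPh3)4, toluene, 100 °C), which has no regiochemical ambiguity, should give (2R)-2-[4-(methoxymethoxy)-3,5-di(prop-2-en-1-yl)phenyl]-7-(methoxymethoxy)-2,3-dihydro-4H-chromen-4-one F5. Olefin cross-metathesis with excess 2-methylbut-2-ene and the second-generation Grubbs catalyst RuCl2(=CHPh)(H2IMes)(PCy3) in CH2Cl2 at 40 °C should then convert both allyl groups into prenyl groups and give 8.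

**Further compounds**

F1 | step 7 | (2R)-7-hydroxy-2-[2,2-dimethyl-8-(3-methylbut-2-en-1-yl)-3-(phenylselanyl)-3,4-dihydro-2H-chromen-6-yl]-2,3-dihydro-4H-chromen-4-one (both epimers at the selenium-bearing carbon) | CC(C)=CCc1cc([C@H]2CC(=O)c3ccc(O)cc3O2)cc2c1OC(C)(C)C(C2)[Se]c1ccccc1
F2 | step 7 | selenoxide of F1, (2R)-7-hydroxy-2-[2,2-dimethyl-8-(3-methylbut-2-en-1-yl)-3-(phenylseleninyl)-3,4-dihydro-2H-chromen-6-yl]-2,3-dihydro-4H-chromen-4-one | CC(C)=CCc1cc([C@H]2CC(=O)c3ccc(O)cc3O2)cc2c1OC(C)(C)C(C2)[Se](=O)c1ccccc1
F3 | step 4 | racemic 2-[3,5-dibromo-4-(methoxymethoxy)phenyl]-7-(methoxymethoxy)-2,3-dihydro-4H-chromen-4-one | COCOc1c(Br)cc(cc1Br)C1CC(=O)c2ccc(OCOC)cc2O1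
F4 | step 4 | (2S)-2-[3,5-dibromo-4-(methoxymethoxy)phenyl]-7-(methoxymethoxy)-2,3-dihydro-4H-chromen-4-one | COCOc1c(Br)cc(cc1Br)[C@@H]1CC(=O)c2ccc(OCOC)cc2O1
F5 | step 5 | (2R)-2-[4-(methoxymethoxy)-3,5-di(prop-2-en-1-yl)phenyl]-7-(methoxymethoxy)-2,3-dihydro-4H-chromen-4-one | COCOc1c(CC=C)cc(cc1CC=C)[C@H]1CC(=O)c2ccc(OCOC)cc2O1
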